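**Retrosynthetic overview**
1. Target ⇒ diene bis-angelate by a late reagent-controlled (Shi) epoxidation of the prenyl alkene ⇒ epoxy triol by one selective double angeloylation.
2. Epoxy triol ⇒ 1,1-dimethylallyl ether by a [2,3]-Wittig rearrangement. This makes the key C8–C9 bond: C8 reacts as an α-alkoxy carbanion (a carbinol carbon with inverted polarity, the alcohol-level relative of an acyl anion) and bonds to the allylic terminus C9. Both carbons are acceptor sites in normal polarity, and the step gives the C8 carbinol and the linear prenyl unit at once.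
3. Ether epoxy diol ⇒ all-cis diol (hydroxyl-directed epoxidation) ⇒ enone by Luche reduction, Mitsunobu inversion and α′-hydroxylation.
4. Enone ether ⇒ 10-chlorocarvone + 2-methylbut-3-en-2-ol ⇒ (R)-carvone, which supplies the carbocycle and its C5 stereocentre.
5. Ring order: the six-membered ring is bought with carvone; the ring oxirane is formed in step 6; the side-chain oxirane in step 9.

Assumption: in the explanations, C1–C6 are the ring carbons in carvone numbering (C1 the former carbonyl carbon, C5 the side-chain carbon) and C7–C11 the side chain (C7 the methylene-bearing carbon, C8 the carbinol carbon); (R)-(−)-carvone, 2-methylbut-3-en-2-ol and angelic acid are bought.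

**Step 1**
Reactants: 1 (R)-(−)-carvone
Product: 2 (5R)-5-(3-chloroprop-1-en-2-yl)-2-methylcyclohex-2-en-1-one (10-chlorocarvone)
Conditions: Ca(OCl)2, solid CO2, CH2Cl2/H2O, 0 °C
Reagents that add atoms: calcium hypochlorite Ca(OCl)2, [Ca+2].[O-]Cl.[O-]Cl
Why: Ene-type allylic chlorination by HOCl formed in the flask attacks only the electron-rich 1,1-disubstituted alkene (the enone alkene is deactivated), placing chlorine on the former methylene carbon with transposition of the double bond and leaving the C5 stereocentre untouched.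

**Step 2**
Reactants: 2 10-chlorocarvone; 3 2-methylbut-3-en-2-ol
Product: 5 (5R)-2-methyl-5-{3-[(2-methylbut-3-en-2-yl)oxy]prop-1-en-2-yl}cyclohex-2-en-1-one, via allylic iodide 4 (not isolated)
Conditions: NaI, acetone, rt, dark; filter, evaporate; then 3 (5 equiv), AgOTf, 2,6-di-tert-butyl-4-methylpyridine, CH2Cl2, −40 → 0 °C, dark
Reagents that add atoms: none
Why: Finkelstein exchange gives the more reactive allylic iodide, and silver-assisted displacement (a Williamson-type etherification run without alkoxide base) lets the tertiary alcohol oxygen attack the primary allylic carbon, whose two termini are equivalent, while the base-free medium avoids the intramolecular enolate alkylation that 10-halocarvones undergo with alkoxides; no stereocentre is touched.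

**Step 3**
Reactants: 5 ether enone
Product: 7 (5S,6S)-6-hydroxy-2-methyl-5-{3-[(2-methylbut-3-en-2-yl)oxy]prop-1-en-2-yl}cyclohex-2-en-1-one (hydroxyl trans to the side chain), via lithium dienolate 6 (not isolated)
Conditions: LDA (LiN(iPr)2), THF, −78 °C; then trans-2-(phenylsulfonyl)-3-phenyloxaziridine, −78 °C; AcOH quench
Reagents that add atoms: trans-2-(phenylsulfonyl)-3-phenyloxaziridine (Davis oxaziridine), O=S(=O)(N1OC1c1ccccc1)c1ccccc1
Why: Kinetic α′-deprotonation gives the cross-conjugated lithium dienolate, and Davis oxaziridine hydroxylation delivers oxygen to C6 on the face opposite the adjacent C5 side chain (substrate control, trans isomer expected as the major product and purified by chromatography); the allyl ether CH2 is far less acidic and is not touched.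

**Step 4**
Reactants: 7 trans hydroxy ketone
Product: 8 (1R,6S)-3-methyl-2-oxo-6-{3-[(2-methylbut-3-en-2-yl)oxy]prop-1-en-2-yl}cyclohex-3-en-1-yl 4-nitrobenzoate (ester oxygen cis to the side chain)
Conditions: PPh3, DIAD, 4-nitrobenzoic acid, THF, 0 °C → rt
Reagents that add atoms: 4-nitrobenzoic acid, OC(=O)c1ccc(cc1)[N+](=O)[O-]
Why: Mitsunobu reaction: the equatorial C6 hydroxyl is activated as its oxyphosphonium salt and displaced by 4-nitrobenzoate with SN2 inversion at this carbonyl-activated carbon (sterically the same situation as the menthol to neomenthyl ester inversion), which puts the C6 oxygen cis to the side chain.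

**Step 5**
Reactants: 8 cis keto ester
Product: 10 (1R,2S,6S)-3-methyl-6-{3-[(2-methylbut-3-en-2-yl)oxy]prop-1-en-2-yl}cyclohex-3-ene-1,2-diol (both hydroxyls cis to the side chain), via hydroxy ester 9 (not isolated)
Conditions: NaBH4, CeCl3·7H2O, MeOH, −40 °C; extractive work-up; then K2CO3 (cat.), MeOH, 0 °C → rt
Reagents that add atoms: none
Why: Luche reduction: the small cerium-modified borohydride adds 1,2 to the enone along the axial trajectory, anti to the axial C6 acyloxy group and on the face that also gives the cis-carveol pattern, so the new C1 hydroxyl is cis to both the C6 oxygen and the C5 side chain, and catalytic K2CO3 in methanol then transesterifies the 4-nitrobenzoate away.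

**Step 6**
Reactants: 10 all-cis diol
Product: 11 (1R,2R,3R,4S,6S)-1-methyl-4-{3-[(2-methylbut-3-en-2-yl)oxy]prop-1-en-2-yl}-7-oxabicyclo[4.1.0]heptane-2,3-diol (oxirane oxygen cis to both hydroxyls)
Conditions: VO(acac)2 (3 mol %), t-BuOOH (1.2 equiv), CH2Cl2, 0 °C → rt
Reagents that add atoms: tert-butyl hydroperoxide, CC(C)(C)OO
Why: Hydroxyl-directed epoxidation (Sharpless–Michaelson VO(acac)2/t-BuOOH): the vanadium alkylperoxide bound to the allylic C1 hydroxyl (and to the cis homoallylic C6 hydroxyl) delivers oxygen to the C2=C3 alkene on the hydroxyl-bearing face, while the 1,1-disubstituted and vinyl alkenes, which have no allylic hydroxyl, react far more slowly.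

**Step 7**
Reactants: 11 epoxy diol ether
Product: 14 (1R,2R,3R,4S,6S)-4-[(3S)-3-hydroxy-6-methylhepta-1,5-dien-2-yl]-1-methyl-7-oxabicyclo[4.1.0]heptane-2,3-diol, via lithiated allyl ether 12 (not isolated), via trilithium alkoxide 13 (not isolated)
Conditions: n-BuLi (3.3 equiv), THF, −78 → −50 °C; then H2O
Reagents that add atoms: none
Why: Proposed new method: the [2,3]-Wittig rearrangement of bis-allylic ethers is established, and here the α-alkoxyallyl carbanion at C8 (the only α-oxygenated C–H, the other ether carbon being quaternary) attacks the vinyl CH2 of the 1,1-dimethylallyl group through the five-membered envelope transition state to give only the linear prenyl carbinol, while the new element is that the neighbouring cis C6 lithium alkoxide is expected to direct the lithiation and hold lithium on its own face of the Z-configured oxyallyl anion, so that C–C bond formation with inversion on the opposite face gives the 8S carbinol, the closest known reactions being [2,3]-Wittig shifts that proceed with inversion at the lithium-bearing carbon and alkoxide-directed (complex-induced proximity) lithiations.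

**Step 8**
Reactants: 14 epoxy triol; 15 angelic acid
Product: 16 (1S,2R,3R,4S,6S)-3-hydroxy-1-methyl-4-[(3S)-6-methyl-3-{[(2Z)-2-methylbut-2-enoyl]oxy}hepta-1,5-dien-2-yl]-7-oxabicyclo[4.1.0]heptan-2-yl (2Z)-2-methylbut-2-enoate
Conditions: 15 (2.4 equiv), 2,4,6-trichlorobenzoyl chloride (2.4 equiv), Et3N, toluene, rt; then 14, 60 °C, no DMAP
Reagents that add atoms: none
Why: Yamaguchi-type mixed-anhydride esterification without DMAP keeps the Z geometry of the angelate, and the acyclic allylic C8 hydroxyl and the equatorial C1 hydroxyl are acylated in preference to the axial C6 hydroxyl, which is flanked by two substituted carbons and hydrogen-bonded to the syn oxirane oxygen (the equatorial ester is also the thermodynamically favoured one should acyl migration occur); no stereocentre changes.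

**Step 9**
Reactants: 16 diene bis-angelate
Product: 17 (1S,2R,3R,4S,6S)-4-[(3S)-4-[(2R)-3,3-dimethyloxiran-2-yl]-3-{[(2Z)-2-methylbut-2-enoyl]oxy}but-1-en-2-yl]-3-hydroxy-1-methyl-7-oxabicyclo[4.1.0]heptan-2-yl (2Z)-2-methylbut-2-enoate (CNP0296086.3)
Conditions: D-fructose-derived Shi ketone (30 mol %), KHSO5 (as Oxone, 1.4 equiv), K2CO3, Bu4NHSO4, MeCN/CH2(OMe)2, aqueous Na2B4O7 buffer, 0 °C
Reagents that add atoms: potassium peroxymonosulfate KHSO5, [K+].[O-]S(=O)(=O)OO
Why: Shi asymmetric epoxidation: the chiral dioxirane formed from the D-fructose-derived ketone and KHSO5 epoxidises the electron-rich trisubstituted C10=C11 alkene through the spiro transition state that gives the R oxirane for R–CH2–CH=CMe2 olefins (reagent control), while the 1,1-disubstituted alkene bearing an allylic ester and the two electron-poor angelate alkenes react much more slowly.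

**Compound list**
1 | (R)-(−)-carvone, (5R)-2-methyl-5-(prop-1-en-2-yl)cyclohex-2-en-1-one | C=C(C)[C@@H]1CC=C(C)C(=O)C1 | starting material
2 | (5R)-5-(3-chloroprop-1-en-2-yl)-2-methylcyclohex-2-en-1-one | C=C(CCl)[C@@H]1CC=C(C)C(=O)C1 | intermediate
3 | 2-methylbut-3-en-2-ol | CC(C)(O)C=C | starting material
4 | (5R)-5-(3-iodoprop-1-en-2-yl)-2-methylcyclohex-2-en-1-one (not isolated) | C=C(CI)[C@@H]1CC=C(C)C(=O)C1 | intermediate
5 | (5R)-2-methyl-5-{3-[(2-methylbut-3-en-2-yl)oxy]prop-1-en-2-yl}cyclohex-2-en-1-one | C=C(COC(C)(C)C=C)[C@@H]1CC=C(C)C(=O)C1 | intermediate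
6 | lithium (3R)-6-methyl-3-{3-[(2-methylbut-3-en-2-yl)oxy]prop-1-en-2-yl}cyclohexa-1,5-dien-1-olate (not isolated) | [Li+].C=C(COC(C)(C)C=C)[C@@H]1CC=C(C)C([O-])=C1 | intermediate
7 | (5S,6S)-6-hydroxy-2-methyl-5-{3-[(2-methylbut-3-en-2-yl)oxy]prop-1-en-2-yl}cyclohex-2-en-1-one | C=C(COC(C)(C)C=C)[C@@H]1CC=C(C)C(=O)[C@H]1O | intermediate
8 | (1R,6S)-3-methyl-2-oxo-6-{3-[(2-methylbut-3-en-2-yl)oxy]prop-1-en-2-yl}cyclohex-3-en-1-yl 4-nitrobenzoate | C=C(COC(C)(C)C=C)[C@@H]1CC=C(C)C(=O)[C@@H]1OC(=O)c2ccc(cc2)[N+](=O)[O-] | intermediate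
9 | (1R,2S,6S)-2-hydroxy-3-methyl-6-{3-[(2-methylbut-3-en-2-yl)oxy]prop-1-en-2-yl}cyclohex-3-en-1-yl 4-nitrobenzoate (not isolated) | C=C(COC(C)(C)C=C)[C@@H]1CC=C(C)[C@H](O)[C@@H]1OC(=O)c2ccc(cc2)[N+](=O)[O-] | intermediate
10 | (1R,2S,6S)-3-methyl-6-{3-[(2-methylbut-3-en-2-yl)oxy]prop-1-en-2-yl}cyclohex-3-ene-1,2-diol | C=C(COC(C)(C)C=C)[C@@H]1CC=C(C)[C@H](O)[C@@H]1O | intermediate
11 | (1R,2R,3R,4S,6S)-1-methyl-4-{3-[(2-methylbut-3-en-2-yl)oxy]prop-1-en-2-yl}-7-oxabicyclo[4.1.0]heptane-2,3-diol | C=C(COC(C)(C)C=C)[C@@H]1C[C@@H]2O[C@]2(C)[C@H](O)[C@@H]1O | intermediate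
12 | trilithium derivative of 11: both ring hydroxyls as lithium alkoxides, carbanion at the OCH2 carbon (C8) (not isolated) | [Li+].[Li+].[Li+].C=C([CH-]OC(C)(C)C=C)[C@@H]1C[C@@H]2O[C@]2(C)[C@H]([O-])[C@@H]1[O-] | intermediate
13 | trilithium trialkoxide of 14 (not isolated) | [Li+].[Li+].[Li+].C=C([C@H](CC=C(C)C)[O-])[C@@H]1C[C@@H]2O[C@]2(C)[C@H]([O-])[C@@H]1[O-] | intermediate
14 | (1R,2R,3R,4S,6S)-4-[(3S)-3-hydroxy-6-methylhepta-1,5-dien-2-yl]-1-methyl-7-oxabicyclo[4.1.0]heptane-2,3-diol | C=C([C@H](CC=C(C)C)O)[C@@H]1C[C@@H]2O[C@]2(C)[C@H](O)[C@@H]1O | intermediate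
15 | angelic acid, (2Z)-2-methylbut-2-enoic acid | C/C=C(/C)C(=O)O | starting material
16 | (1S,2R,3R,4S,6S)-3-hydroxy-1-methyl-4-[(3S)-6-methyl-3-{[(2Z)-2-methylbut-2-enoyl]oxy}hepta-1,5-dien-2-yl]-7-oxabicyclo[4.1.0]heptan-2-yl (2Z)-2-methylbut-2-enoate | C=C([C@H](CC=C(C)C)OC(=O)/C(C)=C\C)[C@@H]1C[C@@H]2O[C@]2(C)[C@H](OC(=O)/C(C)=C\C)[C@@H]1O | intermediate
17 | CNP0296086.3, (1S,2R,3R,4S,6S)-4-[(3S)-4-[(2R)-3,3-dimethyloxiran-2-yl]-3-{[(2Z)-2-methylbut-2-enoyl]oxy}but-1-en-2-yl]-3-hydroxy-1-methyl-7-oxabicyclo[4.1.0]heptan-2-yl (2Z)-2-methylbut-2-enoate | C=C([C@H](C[C@H]1OC1(C)C)OC(=O)/C(C)=C\C)[C@@H]1C[C@@H]2O[C@]2(C)[C@H](OC(=O)/C(C)=C\C)[C@@H]1O | target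

Note on descriptors: the methyl-bearing oxirane carbon is written 1R in 11–14 and 1S in 16 and 17 only because acylation of the neighbouring oxygen changes the CIP ranking; its geometry does not change.

Where each stereocentre is set: C5 from carvone; C6 in steps 3 and 4; C1 in step 5; both oxirane carbons of the ring in step 6; C8 in step 7; C10 in step 9.

**Totals**
Total step count: 9. Longest linear sequence: 9 steps (1 → 17).

**Three steps most likely to fail**

Step 7 (yield of the trianion rearrangement and the face selectivity at C8). The fallback sets out from 11. Both hydroxyls are silylated (TESOTf, 2,6-lutidine, CH2Cl2, −78 °C) to the bis(triethylsilyl) ether F1. The [2,3]-Wittig shift is run on this neutral substrate (n-BuLi, THF, −78 °C) to the rearranged alcohol as a C8 epimer mixture F2. This is oxidised with Dess–Martin periodinane and NaHCO3 to the β,γ-unsaturated enone F3. Reduction with (R)-2-methyl-CBS-oxazaborolidine and catecholborane (toluene, −78 °C; the 1-substituted vinyl group acts as the large group) gives the 8S alcohol F4. Removal of both silyl groups with Bu4NF comes back to the route at 14. The C8 stereocentre is then set by a reagent-controlled reduction instead of by the rearrangement.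

Step 8 (selectivity between the C1 and C6 hydroxyls, over-acylation). The fallback sets out from 14. Heating with Bu2SnO in toluene with removal of water gives the dibutylstannylene acetal F5 of the cis diol. The tin acetal reacts with 1.1 equiv of the angelic mixed anhydride at rt at its equatorial oxygen only, giving the C1 mono-angelate F6. A second, separate acylation of the side-chain C8 hydroxyl (mixed anhydride, Et3N, toluene, 60 °C) comes back to the route at 16. The regiochemistry is then fixed by tin-acetal activation instead of by intrinsic reactivity.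

Step 2 (silver-assisted alkylation of a hindered, ionisable tertiary allylic alcohol). The fallback sets out from 2. Displacement with HCO2Na in DMF gives 10-formyloxycarvone F7, and catalytic K2CO3 in methanol gives 10-hydroxycarvone F8. Its primary hydroxyl is alkylated with 2-methylbut-3-yn-2-yl 2,2,2-trichloroacetimidate and catalytic BF3·OEt2 (CH2Cl2/cyclohexane, 0 °C) to the 1,1-dimethylpropargyl ether F9. Semi-hydrogenation of the terminal alkyne (H2, Pd/CaCO3 poisoned with Pb(OAc)2, quinoline) comes back to the route at 5. The ether oxygen then comes from the carvone fragment, and the tertiary carbon enters as a propargylic electrophile that cannot undergo allylic transposition.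

**Further compounds**
F1 | step 7 | bis(triethylsilyl) ether of 11 | C=C(COC(C)(C)C=C)[C@@H]1C[C@@H]2O[C@]2(C)[C@H](O[Si](CC)(CC)CC)[C@@H]1O[Si](CC)(CC)CC
F2 | step 7 | rearranged alcohol, bis(triethylsilyl) ether, mixture of C8 epimers | C=C(C(CC=C(C)C)O)[C@@H]1C[C@@H]2O[C@]2(C)[C@H](O[Si](CC)(CC)CC)[C@@H]1O[Si](CC)(CC)CC
F3 | step 7 | C8 ketone (6-methylhepta-1,5-dien-3-one side chain), bis(triethylsilyl) ether | C=C(C(=O)CC=C(C)C)[C@@H]1C[C@@H]2O[C@]2(C)[C@H](O[Si](CC)(CC)CC)[C@@H]1O[Si](CC)(CC)CC
F4 | step 7 | 8S alcohol, bis(triethylsilyl) ether of 14 | C=C([C@H](CC=C(C)C)O)[C@@H]1C[C@@H]2O[C@]2(C)[C@H](O[Si](CC)(CC)CC)[C@@H]1O[Si](CC)(CC)CC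
F5 | step 8 | dibutylstannylene acetal of the ring cis diol of 14 | C=C([C@H](CC=C(C)C)O)[C@@H]1C[C@@H]2O[C@]2(C)[C@@H]3O[Sn](CCCC)(CCCC)O[C@H]13
F6 | step 8 | C1 mono-angelate of 14 (side-chain and C6 hydroxyls free) | C=C([C@H](CC=C(C)C)O)[C@@H]1C[C@@H]2O[C@]2(C)[C@H](OC(=O)/C(C)=C\C)[C@@H]1O
F7 | step 2 | 10-formyloxycarvone, 2-[(1R)-4-methyl-5-oxocyclohex-3-en-1-yl]prop-2-en-1-yl formate | C=C(COC=O)[C@@H]1CC=C(C)C(=O)C1
F8 | step 2 | 10-hydroxycarvone, (5R)-5-(3-hydroxyprop-1-en-2-yl)-2-methylcyclohex-2-en-1-one | C=C(CO)[C@@H]1CC=C(C)C(=O)C1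
F9 | step 2 | (5R)-2-methyl-5-{3-[(2-methylbut-3-yn-2-yl)oxy]prop-1-en-2-yl}cyclohex-2-en-1-one | C=C(COC(C)(C)C#C)[C@@H]1CC=C(C)C(=O)C1
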